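T = top flavan (free O3), M = middle gallate unit, B = bottom gallate unit. Flavan numbering is used, and α is the face that carries the 2-aryl groups. Read from the SMILES, the target is T-(4α→8)-M-(4β→8)-B.
Feature used: ring A of T is tied to the rest only through O1–C8a and C4–C4a, with O5 ortho to C4a. This is the polarity of 3,5-dialkoxybenzyne (nucleophile at the distal carbon, anion beside oxygen). T C4 holds M C8 on the α face, cis to O3 and to the 2-aryl group, so H-4 has to enter from the β face.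
Disconnections, last bond first: the two gallate esters; T C4–H (hydride onto the C4 cation); T O1–C8a and T C4–C4a (aryne plus a syn-aldol ketone seated on M C8); acyl C–M C8 (aryllithium plus Weinreb amide); M C4–B C8 (C4 cation plus B).
Rings: all rings of M and B come intact from (−)-epicatechin, ring B of T from 3,4-bis(benzyloxy)benzaldehyde, and ring A of T from the aryne. Ring C of T is the only ring that is closed (step 15).
M and B are joined before T is built. The C8 bromine first caps the M electrophile and then serves as the lithium handle, and no C4 oxidation has to be run on a compound that holds the doubly benzylic, β-exposed T C4–H.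

Key step: step 15

Assumption: 29 is drawn as the C4 epimer expected on steric grounds (M aryl β, hydroxyl α); the other epimer would give the same cation 30 and therefore the same 31.

Step 1
Reactants: 1 3,5-bis(benzyloxy)phenol
Product: 2 2-bromo-3,5-bis(benzyloxy)phenol
Conditions: NBS (1.0 equiv), i-Pr2NH (10 mol %), CH2Cl2, −78 → 0 °C
Reagents that add atoms: N-bromosuccinimide, O=C1CCC(=O)N1Br
Why: Amine-catalysed NBS bromination of a phenol (electrophilic aromatic substitution) is ortho-directed, C2 and C6 are equivalent and C4 is shielded by two benzyloxy groups, so one equivalent at low temperature should give the bromide with bromine between OH and OBn.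

Step 2
Reactants: 2 2-bromo-3,5-bis(benzyloxy)phenol
Product: 5 3,5-bis(benzyloxy)-2-(trimethylsilyl)phenyl trifluoromethanesulfonate, via aryl trimethylsilyl ether 3 (not isolated), via lithium 2-silylphenoxide 4 (not isolated)
Conditions: (Me3Si)2NH, THF, 65 °C, then evaporate; n-BuLi, THF, −78 °C; Tf2O, −78 → 0 °C
Reagents that add atoms: hexamethyldisilazane, C[Si](C)(C)N[Si](C)(C)C; triflic anhydride, O=S(=O)(OS(=O)(=O)C(F)(F)F)C(F)(F)F
Why: This is the usual route to o-silylaryl triflates, namely O-silylation, bromine–lithium exchange (faster at −78 °C than benzylic deprotonation), 1,3 O-to-C silyl shift (retro-Brook rearrangement) and triflation of the released phenoxide, which leaves SiMe3 on the carbon next to the 3-benzyloxy group.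

Step 3
Reactants: 6 (−)-epicatechin
Product: 7 5,7,3',4'-tetra-O-benzyl-(−)-epicatechin (2R,3R; 3-OH free)
Conditions: BnBr (4.4 equiv), K2CO3, DMF, rt, Ar
Reagents that add atoms: benzyl bromide, BrCc1ccccc1
Why: In this Williamson ether synthesis K2CO3 ionises only the four phenols, so the secondary 3-OH stays free and C2 and C3 are not touched as long as the mixture is kept at room temperature under argon.

Step 4
Reactants: 7 5,7,3',4'-tetra-O-benzylepicatechin
Product: 8 3-O-TBS-5,7,3',4'-tetra-O-benzylepicatechin (unit B nucleophile)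
Conditions: TBSCl, imidazole, DMF, rt
Reagents that add atoms: tert-butyldimethylsilyl chloride, CC(C)(C)[Si](C)(C)Cl
Why: Imidazole-promoted silylation of the only free hydroxyl gives a B unit without an ester, which is needed because an aryllithium is made in its presence in step 13.

Step 5
Reactants: 7 5,7,3',4'-tetra-O-benzylepicatechin
Product: 9 8-bromo-5,7,3',4'-tetra-O-benzylepicatechin
Conditions: NBS (1.0 equiv), CH2Cl2, −78 °C → rt
Reagents that add atoms: N-bromosuccinimide, O=C1CCC(=O)N1Br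
Why: Electrophilic aromatic bromination goes to C8, the most nucleophilic position of a 5,7-dibenzyloxyflavan A ring, and one equivalent of NBS at low temperature should stop at the monobromide.

Step 6
Reactants: 9 8-bromo-5,7,3',4'-tetra-O-benzylepicatechin
Product: 10 8-bromo-3-O-TBS-5,7,3',4'-tetra-O-benzylepicatechin
Conditions: TBSCl, imidazole, DMF, rt
Reagents that add atoms: tert-butyldimethylsilyl chloride, CC(C)(C)[Si](C)(C)Cl
Why: Standard silylation protects O3 with a group that tolerates t-BuLi and brief acid and stays orthogonal to the benzyl ethers.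

Step 7
Reactants: 10 8-bromo-3-O-TBS-5,7,3',4'-tetra-O-benzylepicatechin
Product: 11 8-bromo-4β-(2-ethoxyethoxy)-3-O-TBS-5,7,3',4'-tetra-O-benzylepicatechin
Conditions: DDQ (2 equiv), EtOCH2CH2OH (8 equiv), CH2Cl2, rt
Reagents that add atoms: 2-ethoxyethanol, CCOCCO
Why: In this DDQ benzylic oxidation, hydride abstraction from C4 gives the cation stabilised by ring A and the alcohol adds on the β face, trans to the 3-silyloxy and 2-aryl groups, which installs a 4β leaving group.

Step 8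
Reactants: 11 8-bromo-4β-(2-ethoxyethoxy) M electrophile; 8 unit B nucleophile (3 equiv)
Product: 13 8-bromo-3-O-TBS-tetra-O-benzylepicatechin-(4β→8)-3-O-TBS-tetra-O-benzylepicatechin (Br–M–B dimer), via M C4 cation 12 (not isolated)
Conditions: TMSOTf (0.2 equiv), CH2Cl2, −78 °C
Reagents that add atoms: none
Why: In this Lewis-acid-promoted SN1/Friedel–Crafts coupling of a flavan-4-yl cation, C8 of 8 attacks 12 on the β face opposite to the 3-silyloxy and 2-aryl groups, which sets M C4 (4β, 3,4-trans), while the bromine at M C8 keeps the electrophile from condensing with itself.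

Step 9
Reactants: 14 (S)-4-benzyloxazolidin-2-one; 15 benzyloxyacetyl chloride
Product: 17 (S)-4-benzyl-3-(benzyloxyacetyl)oxazolidin-2-one, via lithium oxazolidinide 16 (not isolated)
Conditions: n-BuLi, THF, −78 °C; 15, −78 → 0 °C
Reagents that add atoms: none
Why: N-acylation of the lithiated oxazolidinone with an acid chloride is the standard entry to glycolate imides and does not touch the auxiliary stereocentre.

Step 10
Reactants: 17 glycolate imide; 18 3,4-bis(benzyloxy)benzaldehyde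
Product: 21 (S)-4-benzyl-3-[(2S,3R)-2-benzyloxy-3-[3,4-bis(benzyloxy)phenyl]-3-hydroxypropanoyl]oxazolidin-2-one (syn), via Z boron enolate 19 (not isolated), via boron aldolate 20 (not isolated)
Conditions: n-Bu2BOTf, Et3N, CH2Cl2, −78 → 0 °C; 18, −78 → 0 °C; pH 7 buffer, MeOH, 30% H2O2, 0 °C
Reagents that add atoms: none
Why: In the Evans syn aldol reaction the Z boron enolate 19 reacts through a closed chair transition state on the face away from the benzyl group of the (S)-auxiliary, which sets the (2S,3R) syn pair that becomes T C3 and T C2.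

Step 11
Reactants: 21 syn aldol imide
Product: 22 (2S,3R)-2-benzyloxy-3-[3,4-bis(benzyloxy)phenyl]-3-hydroxy-N-methoxy-N-methylpropanamide
Conditions: MeNH(OMe)·HCl, Me3Al, THF, 0 °C → rt; aq potassium sodium tartrate
Reagents that add atoms: N,O-dimethylhydroxylamine hydrochloride, CNOC.Cl
Why: Aluminium-amide transamidation (Weinreb amide synthesis) is assisted by the free β-hydroxyl and removes the auxiliary under conditions too mild for retro-aldol cleavage or epimerisation.

Step 12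
Reactants: 22 hydroxy Weinreb amide
Product: 23 (2S,3R)-2-benzyloxy-3-[3,4-bis(benzyloxy)phenyl]-N-methoxy-N-methyl-3-(triethylsilyloxy)propanamide
Conditions: TESCl, imidazole, CH2Cl2, 0 °C → rt
Reagents that add atoms: chlorotriethylsilane, CC[Si](Cl)(CC)CC
Why: Silylation masks the only acidic proton before the aryllithium step, and a TES ether is chosen because it can later be removed beside the two TBS ethers.

Step 13
Reactants: 13 Br–M–B dimer; 23 TES-protected Weinreb amide (1.5 equiv)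
Product: 25 M-8-yl ketone: 13 in which Br at M C8 is replaced by the (2S,3R)-2-benzyloxy-3-[3,4-bis(benzyloxy)phenyl]-3-(triethylsilyloxy)propanoyl group, via M 8-lithio dimer 24 (not isolated)
Conditions: 13, t-BuLi (2.0 equiv), THF, −78 °C; 23, −78 → −30 °C; aq NH4Cl
Reagents that add atoms: none
Why: Bromine–lithium exchange is followed by a Weinreb ketone synthesis in which the chelated tetrahedral adduct holds until the quench, so no second addition takes place and the α-stereocentre is never exposed to base as a ketone.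

Step 14
Reactants: 25 TES-protected M-8-yl ketone
Product: 26 (2S,3R)-2-benzyloxy-3-[3,4-bis(benzyloxy)phenyl]-3-hydroxy-1-(M-8-yl)propan-1-one (syn aldol; M–B part as in 13)
Conditions: HF·pyridine, pyridine, THF, 0 °C
Reagents that add atoms: none
Why: Buffered HF·pyridine cleaves the triethylsilyl ether much faster than secondary TBS ethers, and the nearly neutral medium should spare the aldol from retro-aldol cleavage, elimination and epimerisation.

Step 15
Reactants: 26 syn aldol M-8-yl ketone; 5 3,5-bis(benzyloxy)-2-(trimethylsilyl)phenyl triflate (3 equiv, in portions)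
Product: 29 4-hydroxy-4-(M-8-yl) T flavan: 2,3-cis 3,5,7,3',4'-penta-O-benzylflavan-4α-ol with M C8 on C4β (M–B part as in 13), via 3,5-bis(benzyloxy)benzyne 27 (not isolated), via C4a aryl anion 28 (not isolated)
Conditions: CsF (6 equiv), 18-crown-6 (3 equiv), 4 Å MS, THF, 0 °C → rt
Reagents that add atoms: none
Why: Proposed new method: fluoride attacks the silyl group of 5 and triflate leaves, so aryne 27 is set free beside the fluoride-hydrogen-bonded C2 hydroxyl of 26; this oxygen adds to the aryne carbon remote from the flanking benzyloxy group (T O1–C8a), the resulting anion 28 sits at C4a beside the σ-withdrawing O5 and adds at once to the ketone carbon held next to it (T C4–C4a), and the tertiary alkoxide then takes the proton back. The closest known reaction type is the fluoride-triggered annulation of arynes with 2-hydroxyaryl aldehydes and ketones to xanthen-9-ols (O-addition, then carbonyl capture), and what is new is an aliphatic β-hydroxy ketone as the O,C-partner. Ring C of T closes in a 6-exo-trig mode, with the carbonyl oxygen outside the new ring. C2 and C3 keep the syn-aldol configuration because neither C–O bond is broken, which gives the 2,3-cis pair; at the new centre C4 the bulky M aryl group should take the pseudo-axial β position, away from the peri 5-benzyloxy group and anti to O3, but this outcome does not matter because step 16 flattens C4. The step needs one aryne orientation, secured by the distortion and inductive pull of the 3-benzyloxy group, and O- before C-attack, secured because the di-ortho-substituted ketone enolises slowly and its carbonyl is reached only by an anion held beside it. THF instead of MeCN removes the external proton source that would quench 28, and low temperature with an excess of quickly released aryne should let the capture outrun retro-aldol cleavage, which is slowed further because the enolate to be expelled is twisted out of conjugation with ring A of M.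

Step 16
Reactants: 29 4-aryl-flavan-4-ol
Product: 31 bis-TBS trimer, via T C4 cation 30 (not isolated)
Conditions: n-Bu3SnH (5 equiv), CF3CO2H (10 equiv), CH2Cl2, 0 °C
Reagents that add atoms: none
Why: In this ionic hydrogenation (SN1 deoxygenation of a tertiary diarylcarbinol) acid ionises C4 to the planar cation 30 and hydride enters from the β face, opposite to the 3-benzyloxy and 2-aryl groups, which leaves the M aryl group α; the tin hydride is preferred to a silane because a cation flanked by two trioxygenated rings is a weak electrophile and must be caught before it loses H-3.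

Step 17
Reactants: 31 bis-TBS trimer
Product: 32 trimer diol (M 3-OH and B 3-OH free; T O3 benzylated)
Conditions: n-Bu4NF, THF, rt → 45 °C
Reagents that add atoms: none
Why: This is a fluoride desilylation in which every other group is an ether, so gentle warming can be used for the hindered M 3-O-TBS group.

Step 18
Reactants: 32 trimer diol; 33 3,4,5-tris(benzyloxy)benzoic acid (5 equiv)
Product: 34 nonadeca-O-benzyl trimer digallate (tri-O-benzylgalloyl on M O3 and B O3)
Conditions: DCC, DMAP, CH2Cl2, rt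
Reagents that add atoms: none
Why: Steglich esterification with an excess of acid acylates both secondary hydroxyls with retention while T O3 is blocked as its benzyl ether, which places gallates on M and B only.

Step 19
Reactants: 34 protected trimer digallate
Product: 35 CNP0279403.2
Conditions: H2 (1 atm), Pd(OH)2/C, THF/MeOH/H2O, rt
Reagents that add atoms: none
Why: Hydrogenolysis over Pd(OH)2/C removes all nineteen benzyl groups (aryl ethers, gallate ethers and the T 3-O-benzyl ether) under neutral conditions that leave the esters, the interflavan bonds and all stereocentres alone.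

Compound list
1 | 3,5-bis(benzyloxy)phenol | Oc1cc(OCc2ccccc2)cc(OCc2ccccc2)c1 | starting material
2 | 2-bromo-3,5-bis(benzyloxy)phenol | Oc1cc(OCc2ccccc2)cc(OCc2ccccc2)c1Br | intermediate
3 | [2-bromo-3,5-bis(benzyloxy)phenoxy]trimethylsilane | C[Si](C)(C)Oc1cc(OCc2ccccc2)cc(OCc2ccccc2)c1Br | intermediate
4 | lithium 3,5-bis(benzyloxy)-2-(trimethylsilyl)phenoxide | [Li+].[O-]c1cc(OCc2ccccc2)cc(OCc2ccccc2)c1[Si](C)(C)C | intermediate
5 | 3,5-bis(benzyloxy)-2-(trimethylsilyl)phenyl triflate | C[Si](C)(C)c1c(OCc2ccccc2)cc(OCc2ccccc2)cc1OS(=O)(=O)C(F)(F)F | intermediate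
6 | (−)-epicatechin | O[C@@H]1Cc2c(O)cc(O)cc2O[C@@H]1c1ccc(O)c(O)c1 | starting material
7 | 5,7,3',4'-tetra-O-benzylepicatechin | O[C@@H]1Cc2c(OCc9ccccc9)cc(OCc9ccccc9)cc2O[C@@H]1c8ccc(OCc9ccccc9)c(OCc9ccccc9)c8 | intermediate
8 | 3-O-TBS-tetra-O-benzylepicatechin | CC(C)(C)[Si](C)(C)O[C@@H]1Cc2c(OCc9ccccc9)cc(OCc9ccccc9)cc2O[C@@H]1c8ccc(OCc9ccccc9)c(OCc9ccccc9)c8 | intermediate
9 | 8-bromo-tetra-O-benzylepicatechin | O[C@@H]1Cc2c(OCc9ccccc9)cc(OCc9ccccc9)c(Br)c2O[C@@H]1c8ccc(OCc9ccccc9)c(OCc9ccccc9)c8 | intermediate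
10 | 8-bromo-3-O-TBS-tetra-O-benzylepicatechin | CC(C)(C)[Si](C)(C)O[C@@H]1Cc2c(OCc9ccccc9)cc(OCc9ccccc9)c(Br)c2O[C@@H]1c8ccc(OCc9ccccc9)c(OCc9ccccc9)c8 | intermediate
11 | 8-bromo-4β-(2-ethoxyethoxy)-3-O-TBS-tetra-O-benzylepicatechin | CC(C)(C)[Si](C)(C)O[C@@H]1[C@@H](OCCOCC)c2c(OCc9ccccc9)cc(OCc9ccccc9)c(Br)c2O[C@@H]1c8ccc(OCc9ccccc9)c(OCc9ccccc9)c8 | intermediate
12 | M C4 cation (triflate ion pair) | CC(C)(C)[Si](C)(C)O[C@@H]1[CH+]c2c(OCc9ccccc9)cc(OCc9ccccc9)c(Br)c2O[C@@H]1c8ccc(OCc9ccccc9)c(OCc9ccccc9)c8.[O-]S(=O)(=O)C(F)(F)F | intermediate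
13 | Br–M–(4β→8)–B dimer, bis-TBS | CC(C)(C)[Si](C)(C)O[C@@H]1[C@@H](c2c(OCc9ccccc9)cc(OCc9ccccc9)c3c2O[C@H](c8ccc(OCc9ccccc9)c(OCc9ccccc9)c8)[C@H](O[Si](C)(C)C(C)(C)C)C3)c2c(OCc9ccccc9)cc(OCc9ccccc9)c(Br)c2O[C@@H]1c8ccc(OCc9ccccc9)c(OCc9ccccc9)c8 | intermediate
14 | (S)-4-benzyloxazolidin-2-one | O=C1N[C@@H](Cc2ccccc2)CO1 | starting material
15 | benzyloxyacetyl chloride | O=C(Cl)COCc1ccccc1 | starting material
16 | lithium salt of 14 | [Li+].O=C1[N-][C@@H](Cc2ccccc2)CO1 | intermediate
17 | (S)-4-benzyl-3-(benzyloxyacetyl)oxazolidin-2-one | O=C(COCc1ccccc1)N1C(=O)OC[C@@H]1Cc1ccccc1 | intermediate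
18 | 3,4-bis(benzyloxy)benzaldehyde | O=Cc1ccc(OCc2ccccc2)c(OCc2ccccc2)c1 | starting material
19 | Z dibutylboron enolate of 17 | CCCCB(CCCC)O/C(=C\OCc1ccccc1)N1C(=O)OC[C@@H]1Cc1ccccc1 | intermediate
20 | dibutylboron aldolate | O=C([C@@H](OCc1ccccc1)[C@H](OB(CCCC)CCCC)c1ccc(OCc2ccccc2)c(OCc2ccccc2)c1)N1C(=O)OC[C@@H]1Cc1ccccc1 | intermediate
21 | (2S,3R) syn aldol imide | O=C([C@@H](OCc1ccccc1)[C@H](O)c1ccc(OCc2ccccc2)c(OCc2ccccc2)c1)N1C(=O)OC[C@@H]1Cc1ccccc1 | intermediate
22 | (2S,3R) hydroxy Weinreb amide | CON(C)C(=O)[C@@H](OCc1ccccc1)[C@H](O)c1ccc(OCc2ccccc2)c(OCc2ccccc2)c1 | intermediate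
23 | (2S,3R) TES-protected Weinreb amide | CON(C)C(=O)[C@@H](OCc1ccccc1)[C@H](O[Si](CC)(CC)CC)c1ccc(OCc2ccccc2)c(OCc2ccccc2)c1 | intermediate
24 | M 8-lithio dimer | CC(C)(C)[Si](C)(C)O[C@@H]1[C@@H](c2c(OCc9ccccc9)cc(OCc9ccccc9)c3c2O[C@H](c8ccc(OCc9ccccc9)c(OCc9ccccc9)c8)[C@H](O[Si](C)(C)C(C)(C)C)C3)c2c(OCc9ccccc9)cc(OCc9ccccc9)c([Li])c2O[C@@H]1c8ccc(OCc9ccccc9)c(OCc9ccccc9)c8 | intermediate
25 | TES-protected M-8-yl ketone | CC(C)(C)[Si](C)(C)O[C@@H]1[C@@H](c2c(OCc9ccccc9)cc(OCc9ccccc9)c3c2O[C@H](c8ccc(OCc9ccccc9)c(OCc9ccccc9)c8)[C@H](O[Si](C)(C)C(C)(C)C)C3)c2c(OCc9ccccc9)cc(OCc9ccccc9)c(C(=O)[C@@H](OCc9ccccc9)[C@H](O[Si](CC)(CC)CC)c8ccc(OCc9ccccc9)c(OCc9ccccc9)c8)c2O[C@@H]1c8ccc(OCc9ccccc9)c(OCc9ccccc9)c8 | intermediate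
26 | syn aldol M-8-yl ketone (key-step precursor) | CC(C)(C)[Si](C)(C)O[C@@H]1[C@@H](c2c(OCc9ccccc9)cc(OCc9ccccc9)c3c2O[C@H](c8ccc(OCc9ccccc9)c(OCc9ccccc9)c8)[C@H](O[Si](C)(C)C(C)(C)C)C3)c2c(OCc9ccccc9)cc(OCc9ccccc9)c(C(=O)[C@@H](OCc9ccccc9)[C@H](O)c8ccc(OCc9ccccc9)c(OCc9ccccc9)c8)c2O[C@@H]1c8ccc(OCc9ccccc9)c(OCc9ccccc9)c8 | intermediate
27 | 3,5-bis(benzyloxy)benzyne | C1#CC(OCc2ccccc2)=CC(OCc2ccccc2)=C1 | intermediate
28 | C4a aryl anion (caesium salt) of the O-arylated aldol | CC(C)(C)[Si](C)(C)O[C@@H]1[C@@H](c2c(OCc9ccccc9)cc(OCc9ccccc9)c3c2O[C@H](c8ccc(OCc9ccccc9)c(OCc9ccccc9)c8)[C@H](O[Si](C)(C)C(C)(C)C)C3)c2c(OCc9ccccc9)cc(OCc9ccccc9)c(C(=O)[C@@H](OCc9ccccc9)[C@H](Oc7cc(OCc9ccccc9)cc(OCc9ccccc9)[c-]7)c8ccc(OCc9ccccc9)c(OCc9ccccc9)c8)c2O[C@@H]1c8ccc(OCc9ccccc9)c(OCc9ccccc9)c8.[Cs+] | intermediate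
29 | 4α-hydroxy-4β-(M-8-yl) T flavan (key-step product) | CC(C)(C)[Si](C)(C)O[C@@H]1[C@@H](c2c(OCc9ccccc9)cc(OCc9ccccc9)c3c2O[C@H](c8ccc(OCc9ccccc9)c(OCc9ccccc9)c8)[C@H](O[Si](C)(C)C(C)(C)C)C3)c2c(OCc9ccccc9)cc(OCc9ccccc9)c([C@@]3(O)c4c(OCc9ccccc9)cc(OCc9ccccc9)cc4O[C@H](c8ccc(OCc9ccccc9)c(OCc9ccccc9)c8)[C@@H]3OCc9ccccc9)c2O[C@@H]1c8ccc(OCc9ccccc9)c(OCc9ccccc9)c8 | intermediate
30 | T C4 cation (trifluoroacetate ion pair) | CC(C)(C)[Si](C)(C)O[C@@H]1[C@@H](c2c(OCc9ccccc9)cc(OCc9ccccc9)c3c2O[C@H](c8ccc(OCc9ccccc9)c(OCc9ccccc9)c8)[C@H](O[Si](C)(C)C(C)(C)C)C3)c2c(OCc9ccccc9)cc(OCc9ccccc9)c([C+]3c4c(OCc9ccccc9)cc(OCc9ccccc9)cc4O[C@H](c8ccc(OCc9ccccc9)c(OCc9ccccc9)c8)[C@@H]3OCc9ccccc9)c2O[C@@H]1c8ccc(OCc9ccccc9)c(OCc9ccccc9)c8.[O-]C(=O)C(F)(F)F | intermediate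
31 | T-(4α→8)-M-(4β→8)-B trimer, bis-TBS | CC(C)(C)[Si](C)(C)O[C@@H]1[C@@H](c2c(OCc9ccccc9)cc(OCc9ccccc9)c3c2O[C@H](c8ccc(OCc9ccccc9)c(OCc9ccccc9)c8)[C@H](O[Si](C)(C)C(C)(C)C)C3)c2c(OCc9ccccc9)cc(OCc9ccccc9)c([C@@H]3c4c(OCc9ccccc9)cc(OCc9ccccc9)cc4O[C@H](c8ccc(OCc9ccccc9)c(OCc9ccccc9)c8)[C@@H]3OCc9ccccc9)c2O[C@@H]1c8ccc(OCc9ccccc9)c(OCc9ccccc9)c8 | intermediate
32 | trimer diol | O[C@@H]1[C@@H](c2c(OCc9ccccc9)cc(OCc9ccccc9)c3c2O[C@H](c8ccc(OCc9ccccc9)c(OCc9ccccc9)c8)[C@H](O)C3)c2c(OCc9ccccc9)cc(OCc9ccccc9)c([C@@H]3c4c(OCc9ccccc9)cc(OCc9ccccc9)cc4O[C@H](c8ccc(OCc9ccccc9)c(OCc9ccccc9)c8)[C@@H]3OCc9ccccc9)c2O[C@@H]1c8ccc(OCc9ccccc9)c(OCc9ccccc9)c8 | intermediate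
33 | 3,4,5-tris(benzyloxy)benzoic acid | OC(=O)c1cc(OCc2ccccc2)c(OCc2ccccc2)c(OCc2ccccc2)c1 | starting material
34 | nonadeca-O-benzyl trimer digallate | O=C(O[C@@H]1[C@@H](c2c(OCc9ccccc9)cc(OCc9ccccc9)c3c2O[C@H](c8ccc(OCc9ccccc9)c(OCc9ccccc9)c8)[C@H](OC(=O)c7cc(OCc9ccccc9)c(OCc9ccccc9)c(OCc9ccccc9)c7)C3)c2c(OCc9ccccc9)cc(OCc9ccccc9)c([C@@H]3c4c(OCc9ccccc9)cc(OCc9ccccc9)cc4O[C@H](c8ccc(OCc9ccccc9)c(OCc9ccccc9)c8)[C@@H]3OCc9ccccc9)c2O[C@@H]1c8ccc(OCc9ccccc9)c(OCc9ccccc9)c8)c7cc(OCc9ccccc9)c(OCc9ccccc9)c(OCc9ccccc9)c7 | intermediate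
35 | CNP0279403.2 | O=C(O[C@@H]1[C@@H](c2c(O)cc(O)c3c2O[C@H](c2ccc(O)c(O)c2)[C@H](OC(=O)c2cc(O)c(O)c(O)c2)C3)c2c(O)cc(O)c([C@@H]3c4c(O)cc(O)cc4O[C@H](c4ccc(O)c(O)c4)[C@@H]3O)c2O[C@@H]1c1ccc(O)c(O)c1)c1cc(O)c(O)c(O)c1 | target

Total step count: 19.
Longest linear sequence: 12 steps (3, 5, 6, 7, 8, 13, 14, 15, 16, 17, 18, 19), from (−)-epicatechin 6.

Steps most likely to fail

Step 15 (the step beyond known chemistry).
- Risk: the alkoxide may fragment by retro-aldol cleavage or epimerise at C3 before it meets the aryne. The aryl anion may be protonated before it closes the ring. Fluoride may strip a TBS group.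
- Fallback: it uses known reaction types only, sets out from 7 and 13, and comes back at 29. Ring A of T is then taken from epicatechin and not from the aryne. O3 of 7 would be benzylated (NaH, BnBr, DMF) to 3,5,7,3',4'-penta-O-benzylepicatechin F1. C4 would be oxidised with DDQ in wet CH2Cl2 to the 4β-alcohol F2, and this alcohol would be oxidised with Dess–Martin periodinane to the 2,3-cis flavan-4-one F3. Aryllithium 24, made from 13 as in step 13, should add to the C4 carbonyl of F3 from the β face, opposite to O3 and the 2-aryl group. This gives 29 and rejoins the route before step 16.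

Step 13.
- Risk: addition of the crowded, di-ortho-substituted aryllithium to the branched amide may be so slow that proton transfer from the α-position of the amide takes over.
- Fallback: it sets out from 23 and 13 and comes back at 25. The acyl transfer is replaced by addition to an aldehyde and re-oxidation. Amide 23 would be reduced with i-Bu2AlH (THF, −78 °C) to (2S,3R)-2-benzyloxy-3-[3,4-bis(benzyloxy)phenyl]-3-(triethylsilyloxy)propanal F4, a smaller and more reactive electrophile. Aryllithium 24 should add to it at −78 °C to give the M-8-yl carbinol F5 as a mixture at the new centre. Dess–Martin periodinane should oxidise both epimers to 25.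

Step 16.
- Risk: the cation may lose H-3 (elimination towards the flav-3-ene, with loss of the C3 configuration). The acid may also cleave the M–B bond or a silyl ether before hydride transfer is complete.
- Fallback: it sets out from 29 and comes back at 31. It uses a neutral radical deoxygenation in place of a cation. The tertiary alkoxide of 29 (KN(SiMe3)2, THF, −78 °C) would be acylated with methyl chlorooxalate to the tertiary methyl oxalate F6. Treatment with n-Bu3SnH/AIBN in toluene at 80 °C (Barton–McCombie-type deoxygenation of a tertiary oxalate) should give the planar C4 radical. This radical takes hydrogen from the tin hydride on the same open β face and so leaves the M aryl group α.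

Further compounds
F1 | step 15 | 3,5,7,3',4'-penta-O-benzylepicatechin | O(Cc9ccccc9)[C@@H]1Cc2c(OCc9ccccc9)cc(OCc9ccccc9)cc2O[C@@H]1c8ccc(OCc9ccccc9)c(OCc9ccccc9)c8
F2 | step 15 | 4β-hydroxy-3,5,7,3',4'-penta-O-benzylepicatechin | O(Cc9ccccc9)[C@@H]1[C@@H](O)c2c(OCc9ccccc9)cc(OCc9ccccc9)cc2O[C@@H]1c8ccc(OCc9ccccc9)c(OCc9ccccc9)c8
F3 | step 15 | 2,3-cis 3,5,7,3',4'-pentakis(benzyloxy)flavan-4-one | O(Cc9ccccc9)[C@@H]1C(=O)c2c(OCc9ccccc9)cc(OCc9ccccc9)cc2O[C@@H]1c8ccc(OCc9ccccc9)c(OCc9ccccc9)c8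
F4 | step 13 | (2S,3R)-2-benzyloxy-3-[3,4-bis(benzyloxy)phenyl]-3-(triethylsilyloxy)propanal | O=C[C@@H](OCc1ccccc1)[C@H](O[Si](CC)(CC)CC)c1ccc(OCc2ccccc2)c(OCc2ccccc2)c1
F5 | step 13 | M-8-yl carbinol (both epimers at the new carbinol carbon) | CC(C)(C)[Si](C)(C)O[C@@H]1[C@@H](c2c(OCc9ccccc9)cc(OCc9ccccc9)c3c2O[C@H](c8ccc(OCc9ccccc9)c(OCc9ccccc9)c8)[C@H](O[Si](C)(C)C(C)(C)C)C3)c2c(OCc9ccccc9)cc(OCc9ccccc9)c(C(O)[C@@H](OCc9ccccc9)[C@H](O[Si](CC)(CC)CC)c8ccc(OCc9ccccc9)c(OCc9ccccc9)c8)c2O[C@@H]1c8ccc(OCc9ccccc9)c(OCc9ccccc9)c8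
F6 | step 16 | methyl oxalate of 29 | CC(C)(C)[Si](C)(C)O[C@@H]1[C@@H](c2c(OCc9ccccc9)cc(OCc9ccccc9)c3c2O[C@H](c8ccc(OCc9ccccc9)c(OCc9ccccc9)c8)[C@H](O[Si](C)(C)C(C)(C)C)C3)c2c(OCc9ccccc9)cc(OCc9ccccc9)c([C@@]3(OC(=O)C(=O)OC)c4c(OCc9ccccc9)cc(OCc9ccccc9)cc4O[C@H](c8ccc(OCc9ccccc9)c(OCc9ccccc9)c8)[C@@H]3OCc9ccccc9)c2O[C@@H]1c8ccc(OCc9ccccc9)c(OCc9ccccc9)c8
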